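Ring B is a β-resorcylate whose C5' carboxyl, C4' and C2' oxygens and C6' pentyl chain are the imprint of a malonate joined to an alk-3-en-2-one, with the ether-bearing C1' as the enone α-carbon. Everything rests on cutting C5'–C6' and C3'–C4'. In one operation dibenzyl malonate adds to, and then cyclises onto, an open-chain 3-aryloxynon-3-en-2-one (Michael addition, Dieckmann closure), delivering all six ring B carbons with every substituent placed; mild oxidation aromatizes. The precursor carries finished ring A, a 4-O-benzyl methyl olivetolate, on the enone α-carbon through its C2 oxygen, a bond made at sp3 carbon by carbenoid O–H insertion, so the doubly flanked diaryl ether is never forged on an arene.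

Key step: step 6

Remark on locants: ring A is numbered as a benzoate (C1 CO2Me, C2 ether oxygen, C4 OH, C6 pentyl). Ring B is numbered C1' (ether carbon), C2' (OMe), C3' (H), C4' (OH), C5' (CO2H), C6' (pentyl). The target is achiral. Every sp3 centre and the alkene geometry met on the way are carried as mixtures and vanish on aromatization.

Step 1
Reactants: 1 (E)-non-3-en-2-one; 2 dimethyl malonate
Product: 4 methyl 2,4-dioxo-6-pentylcyclohexane-1-carboxylate (racemic; keto/enol mixture), via keto diester 3 (not isolated)
Conditions: NaOMe (1.1 equiv), MeOH, 0 °C to reflux; then 1 M HCl, 0 °C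
Reagents that add atoms: none
Why: This is the classical Michael addition–Dieckmann condensation of a malonate with an alk-3-en-2-one, pulled to completion by deprotonation of the acidic cyclic 1,3-dione, and the two new stereocentres arise without control because step 2 deletes them.

Step 2
Reactants: 4 methyl 2,4-dioxo-6-pentylcyclohexane-1-carboxylate
Product: 6 methyl 2,4-dihydroxy-6-pentylbenzoate (methyl olivetolate; ring A), via bromodione 5 (not isolated)
Conditions: Br2 (1.0 equiv), DMF, 0 °C; then 80 °C (not higher)
Reagents that add atoms: none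
Why: In this halogenative aromatization bromine attacks the enol carbon between the two carbonyls and warming expels HBr together with a ring hydrogen so that the dienone tautomerises to the resorcinol, while one equivalent of bromine, DMF as HBr sink and the temperature cap hold back nuclear bromination and ester dealkylation.

Step 3
Reactants: 6 methyl 2,4-dihydroxy-6-pentylbenzoate
Product: 7 methyl 4-(benzyloxy)-2-hydroxy-6-pentylbenzoate
Conditions: BnBr (1.05 equiv), K2CO3 (1.2 equiv), acetone, reflux
Reagents that add atoms: benzyl bromide, BrCc1ccccc1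
Why: In this Williamson ether synthesis the 2-OH is tied up by its hydrogen bond to the ester carbonyl, so a weak base and one equivalent of halide alkylate only the freer and more acidic 4-OH.

Step 4
Reactants: 7 methyl 4-(benzyloxy)-2-hydroxy-6-pentylbenzoate; 8 dimethyl (1-diazo-2-oxopropyl)phosphonate
Product: 9 methyl 4-(benzyloxy)-2-[1-(dimethoxyphosphoryl)-2-oxopropoxy]-6-pentylbenzoate (racemic)
Conditions: Rh2(OAc)4 (2 mol %), 8 (1.5 equiv, syringe pump), 1,2-dichloroethane, 80 °C
Reagents that add atoms: none
Why: Rhodium-carbenoid O–H insertion of an acceptor/acceptor diazo compound into a phenol is a known way to α-aryloxy phosphonates and should work here because the 2-OH is the only O–H left and slow addition keeps carbene dimerisation down; the new stereocentre is racemic and disappears in step 5.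

Step 5
Reactants: 9 methyl 4-(benzyloxy)-2-[1-(dimethoxyphosphoryl)-2-oxopropoxy]-6-pentylbenzoate; 10 hexanal
Product: 11 methyl 4-(benzyloxy)-2-[(2-oxonon-3-en-3-yl)oxy]-6-pentylbenzoate (E/Z mixture; geometry immaterial)
Conditions: LiCl (1.5 equiv), DBU (1.1 equiv), 10 (1.3 equiv), MeCN, 0 °C to rt
Reagents that add atoms: none
Why: In this Horner–Wadsworth–Emmons olefination under Masamune–Roush conditions lithium chelation lets a weak amidine base form the doubly stabilised carbanion without enolising hexanal or touching the hindered ring A ester, and either alkene geometry serves because both lead to the same adduct in step 6.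

Step 6
Reactants: 11 methyl 4-(benzyloxy)-2-[(2-oxonon-3-en-3-yl)oxy]-6-pentylbenzoate; 12 dibenzyl malonate
Product: 14 benzyl 5-[5-(benzyloxy)-2-(methoxycarbonyl)-3-pentylphenoxy]-2,4-dioxo-6-pentylcyclohexane-1-carboxylate (diastereomer and enol mixture), via Michael adduct 13 (not isolated)
Conditions: 12 (1.1 equiv), NaH (1.1 equiv), THF, 0 °C; add 11, rt to 65 °C; then cold 1 M HCl
Reagents that add atoms: none
Why: Proposed new method: sodium dibenzyl malonate attacks C6', the pentyl-bearing β-carbon and only electrophilic alkene carbon of 11 (bond C5'–C6'), proton transfer gives adduct 13, and its methyl-side enolate then acylates on one benzyl ester (bond C3'–C4') with loss of benzyloxide, which the acidic 1,3-dione consumes at once, so both reversible events drain into the stabilised enolate of 14. The closest known reaction type is the Michael–Dieckmann annulation of malonates with alk-3-en-2-ones used in step 1, which also accepts α-alkyl enones; the untested element is the α-aryloxy group, whose lone-pair donation weakens the acceptor, hence a preformed stoichiometric enolate and warming. Ring B closes by a 6-(enolexo)-exo-trig acyl substitution, the enolate on the C1' side being able to reach the malonate esters only through a four-membered ring. The three new stereocentres (C1', C5', C6') are under no control and need none, since step 7 removes them. The step needs chemoselectivity between three esters: the ring A methyl ester is shielded by its two ortho groups, attack on it by the C1' enolate would build a quaternary carbon and yield no acidic product to hold the equilibrium, and hydride as base leaves no free alkoxide to scramble methyl against benzyl. The aryloxide is not lost, because it lies γ to the malonate carbanion and α to the ketone, so no β-elimination pathway exists.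

Step 7
Reactants: 14 benzyl 5-[5-(benzyloxy)-2-(methoxycarbonyl)-3-pentylphenoxy]-2,4-dioxo-6-pentylcyclohexane-1-carboxylate
Product: 16 benzyl 5-[5-(benzyloxy)-2-(methoxycarbonyl)-3-pentylphenoxy]-2,4-dihydroxy-6-pentylbenzoate, via bromodione 15 (not isolated)
Conditions: CuBr2 (2.1 equiv), LiBr (1 equiv), MeCN, 0 °C to 40 °C
Reagents that add atoms: none
Why: This is a halogenative aromatization of the same type as step 2, in which CuBr2 (divalent copper, two moles per two-electron oxidation) brominates C3', the enol carbon between the carbonyls and by far the most nucleophilic site, and loss of HBr with the C6' hydrogen gives the arene at a temperature that spares the benzyl ester, whereas expulsion of the aryloxy group is disfavoured because C6'–H is not acidified and a cation at C1' would sit beside a carbonyl.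

Step 8
Reactants: 16 benzyl 5-[5-(benzyloxy)-2-(methoxycarbonyl)-3-pentylphenoxy]-2,4-dihydroxy-6-pentylbenzoate
Product: 17 benzyl 5-[5-(benzyloxy)-2-(methoxycarbonyl)-3-pentylphenoxy]-2-hydroxy-4-methoxy-6-pentylbenzoate
Conditions: MeI (1.05 equiv), K2CO3 (1.1 equiv), acetone, rt
Reagents that add atoms: iodomethane, CI
Why: This Williamson methylation is governed by the same chelation effect as step 3, since the C4' hydroxyl is hydrogen-bonded to the adjacent benzyl ester and stays protonated while the unchelated C2' hydroxyl para to that ester is alkylated.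

Step 9
Reactants: 17 benzyl 5-[5-(benzyloxy)-2-(methoxycarbonyl)-3-pentylphenoxy]-2-hydroxy-4-methoxy-6-pentylbenzoate
Product: 18 epiphorellic acid 1
Conditions: H2 (1 atm), 10% Pd/C, EtOAc, rt; concentrate without heating
Reagents that add atoms: none
Why: Catalytic hydrogenolysis cleaves the benzyl ether and the benzyl ester under neutral conditions at room temperature, leaving the methyl ester, methyl ether and diaryl ether untouched and avoiding the heat or acid that would decarboxylate the salicylic-type acid.

Compound list
1 | (E)-non-3-en-2-one | CCCCC/C=C/C(C)=O | starting material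
2 | dimethyl malonate | COC(=O)CC(=O)OC | starting material
3 | dimethyl 2-(2-oxononan-4-yl)propanedioate (racemic, not isolated) | CCCCCC(CC(C)=O)C(C(=O)OC)C(=O)OC | intermediate
4 | methyl 2,4-dioxo-6-pentylcyclohexane-1-carboxylate (racemic, keto/enol mixture) | CCCCCC1CC(=O)CC(=O)C1C(=O)OC | intermediate
5 | methyl 3-bromo-2,4-dioxo-6-pentylcyclohexane-1-carboxylate (stereoisomer mixture, not isolated) | CCCCCC1CC(=O)C(Br)C(=O)C1C(=O)OC | intermediate
6 | methyl 2,4-dihydroxy-6-pentylbenzoate | CCCCCc1cc(O)cc(O)c1C(=O)OC | intermediate
7 | methyl 4-(benzyloxy)-2-hydroxy-6-pentylbenzoate | CCCCCc1cc(OCc2ccccc2)cc(O)c1C(=O)OC | intermediate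
8 | dimethyl (1-diazo-2-oxopropyl)phosphonate | CC(=O)C(=[N+]=[N-])P(=O)(OC)OC | starting material
9 | methyl 4-(benzyloxy)-2-[1-(dimethoxyphosphoryl)-2-oxopropoxy]-6-pentylbenzoate (racemic) | CCCCCc1cc(OCc2ccccc2)cc(OC(C(C)=O)P(=O)(OC)OC)c1C(=O)OC | intermediate
10 | hexanal | CCCCCC=O | starting material
11 | methyl 4-(benzyloxy)-2-[(2-oxonon-3-en-3-yl)oxy]-6-pentylbenzoate (E/Z mixture) | CCCCCC=C(Oc1cc(OCc2ccccc2)cc(CCCCC)c1C(=O)OC)C(C)=O | intermediate
12 | dibenzyl malonate | O=C(CC(=O)OCc1ccccc1)OCc1ccccc1 | starting material
13 | dibenzyl 2-{3-[5-(benzyloxy)-2-(methoxycarbonyl)-3-pentylphenoxy]-2-oxononan-4-yl}propanedioate (diastereomer mixture, not isolated) | CCCCCC(C(Oc1cc(OCc2ccccc2)cc(CCCCC)c1C(=O)OC)C(C)=O)C(C(=O)OCc1ccccc1)C(=O)OCc1ccccc1 | intermediate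
14 | benzyl 5-[5-(benzyloxy)-2-(methoxycarbonyl)-3-pentylphenoxy]-2,4-dioxo-6-pentylcyclohexane-1-carboxylate (diastereomer and enol mixture) | CCCCCC1C(Oc2cc(OCc3ccccc3)cc(CCCCC)c2C(=O)OC)C(=O)CC(=O)C1C(=O)OCc1ccccc1 | intermediate
15 | benzyl 5-[5-(benzyloxy)-2-(methoxycarbonyl)-3-pentylphenoxy]-3-bromo-2,4-dioxo-6-pentylcyclohexane-1-carboxylate (stereoisomer mixture, not isolated) | CCCCCC1C(Oc2cc(OCc3ccccc3)cc(CCCCC)c2C(=O)OC)C(=O)C(Br)C(=O)C1C(=O)OCc1ccccc1 | intermediate
16 | benzyl 5-[5-(benzyloxy)-2-(methoxycarbonyl)-3-pentylphenoxy]-2,4-dihydroxy-6-pentylbenzoate | CCCCCc1c(Oc2cc(OCc3ccccc3)cc(CCCCC)c2C(=O)OC)c(O)cc(O)c1C(=O)OCc1ccccc1 | intermediate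
17 | benzyl 5-[5-(benzyloxy)-2-(methoxycarbonyl)-3-pentylphenoxy]-2-hydroxy-4-methoxy-6-pentylbenzoate | CCCCCc1c(Oc2cc(OCc3ccccc3)cc(CCCCC)c2C(=O)OC)c(OC)cc(O)c1C(=O)OCc1ccccc1 | intermediate
18 | epiphorellic acid 1, 2-hydroxy-5-[5-hydroxy-2-(methoxycarbonyl)-3-pentylphenoxy]-4-methoxy-6-pentylbenzoic acid | CCCCCc1cc(O)cc(Oc2c(OC)cc(O)c(C(=O)O)c2CCCCC)c1C(=O)OC | target

Total step count: 9. Longest linear sequence: 9 steps (1 and 2 through to 18); 8, 10 and 12 are bought and enter directly.

Steps most likely to fail

1. Step 6.
- Risk: the conjugate addition may stall or revert, because the alkene is trisubstituted and receives electron density from the aryloxy oxygen. The enolate at C1' may instead acylate on the neighbouring ring A ester in a five-membered closure. The malonate carbanion may also displace the aryloxide in a three-membered closure.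
- Fallback: a copper-catalysed Ullmann diaryl ether synthesis (known chemistry). It sets out from 1, 12 and 7 and comes back to the route at 18.
- Ring B is built first. Enone 1 and malonate 12 are annulated as in step 1 (NaH, THF, reflux) to benzyl 2,4-dioxo-6-pentylcyclohexane-1-carboxylate F1, and CuBr2 in MeCN aromatizes it to benzyl 2,4-dihydroxy-6-pentylbenzoate F2.
- MeI/K2CO3 gives benzyl 2-hydroxy-4-methoxy-6-pentylbenzoate F3, and BnBr/K2CO3 in warm DMF gives benzyl 2-(benzyloxy)-4-methoxy-6-pentylbenzoate F4.
- NBS in MeCN brominates the position between methoxy and pentyl, the site between the two alkoxy groups being more crowded. This gives benzyl 2-(benzyloxy)-5-bromo-4-methoxy-6-pentylbenzoate F5.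
- Coupling of F5 with phenol 7 (CuI, picolinic acid, K3PO4, DMSO, 100 °C) gives benzyl 2-(benzyloxy)-5-[5-(benzyloxy)-2-(methoxycarbonyl)-3-pentylphenoxy]-4-methoxy-6-pentylbenzoate F6. H2 over Pd/C then removes all three benzyl groups to reach 18.

2. Step 7.
- Risk: the oxidation may stop at partly dehydrobrominated material while the new resorcinol ring or ring A is brominated further. The liberated HBr may strip benzyl groups. Aromatization by expulsion of the ring A phenol may compete.
- Fallback: the classical exhaustive bromination followed by reductive debromination. It sets out from 14 and comes back at 18.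
- Buffered excess bromine (Br2, 2 equiv, NaOAc, AcOH, rt) drives 14 through to a single product, benzyl 3-bromo-5-[5-(benzyloxy)-2-(methoxycarbonyl)-3-pentylphenoxy]-2,4-dihydroxy-6-pentylbenzoate F7.
- MeI/K2CO3 methylates the unchelated hydroxyl to give benzyl 3-bromo-5-[5-(benzyloxy)-2-(methoxycarbonyl)-3-pentylphenoxy]-2-hydroxy-4-methoxy-6-pentylbenzoate F8.
- H2 over Pd/C with NaOAc in EtOAc–EtOH cleaves the aryl bromide together with both benzyl groups. Any stray bromine on ring A is erased in the same operation.

3. Step 4.
- Risk: the hydrogen-bonded, ortho-flanked phenol may capture the carbenoid too slowly. Carbene dimerisation, Wolff rearrangement or attack on the benzyl ring would then take over.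
- Fallback: ionic C–O bond formation by opening an α,β-epoxy ketone at its α-carbon with a phenoxide, the known route to 2-aryloxy enones. It sets out from 1 and 7, bypasses 9, and comes back at 11.
- Weitz–Scheffer epoxidation of 1 (H2O2, NaOH, MeOH, 0 °C) gives racemic trans-3,4-epoxynonan-2-one F9.
- Phenol 7 with Cs2CO3 in MeCN at 60 °C opens F9 at C3 to methyl 4-(benzyloxy)-2-[(4-hydroxy-2-oxononan-3-yl)oxy]-6-pentylbenzoate F10. This loses water by E1cB under the same conditions to give 11.

Further compounds
F1 | step 6 | benzyl 2,4-dioxo-6-pentylcyclohexane-1-carboxylate (racemic, keto/enol mixture) | CCCCCC1CC(=O)CC(=O)C1C(=O)OCc1ccccc1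
F2 | step 6 | benzyl 2,4-dihydroxy-6-pentylbenzoate | CCCCCc1cc(O)cc(O)c1C(=O)OCc1ccccc1
F3 | step 6 | benzyl 2-hydroxy-4-methoxy-6-pentylbenzoate | CCCCCc1cc(OC)cc(O)c1C(=O)OCc1ccccc1
F4 | step 6 | benzyl 2-(benzyloxy)-4-methoxy-6-pentylbenzoate | CCCCCc1cc(OC)cc(OCc2ccccc2)c1C(=O)OCc1ccccc1
F5 | step 6 | benzyl 2-(benzyloxy)-5-bromo-4-methoxy-6-pentylbenzoate | CCCCCc1c(Br)c(OC)cc(OCc2ccccc2)c1C(=O)OCc1ccccc1
F6 | step 6 | benzyl 2-(benzyloxy)-5-[5-(benzyloxy)-2-(methoxycarbonyl)-3-pentylphenoxy]-4-methoxy-6-pentylbenzoate | CCCCCc1c(Oc2cc(OCc3ccccc3)cc(CCCCC)c2C(=O)OC)c(OC)cc(OCc2ccccc2)c1C(=O)OCc1ccccc1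
F7 | step 7 | benzyl 3-bromo-5-[5-(benzyloxy)-2-(methoxycarbonyl)-3-pentylphenoxy]-2,4-dihydroxy-6-pentylbenzoate | CCCCCc1c(Oc2cc(OCc3ccccc3)cc(CCCCC)c2C(=O)OC)c(O)c(Br)c(O)c1C(=O)OCc1ccccc1
F8 | step 7 | benzyl 3-bromo-5-[5-(benzyloxy)-2-(methoxycarbonyl)-3-pentylphenoxy]-2-hydroxy-4-methoxy-6-pentylbenzoate | CCCCCc1c(Oc2cc(OCc3ccccc3)cc(CCCCC)c2C(=O)OC)c(OC)c(Br)c(O)c1C(=O)OCc1ccccc1
F9 | step 4 | trans-3,4-epoxynonan-2-one (racemic, one enantiomer drawn) | CCCCC[C@H]1O[C@@H]1C(C)=O
F10 | step 4 | methyl 4-(benzyloxy)-2-[(4-hydroxy-2-oxononan-3-yl)oxy]-6-pentylbenzoate (racemic, configuration not carried on) | CCCCCC(O)C(Oc1cc(OCc2ccccc2)cc(CCCCC)c1C(=O)OC)C(C)=O
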